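Ring A is closed last, between the carbinol carbon C3 and the quaternary carbon C4. The key step exploits that C4 with its two methyl groups, bonded to ring-fusion carbon C5, is the CMe2 bridge of a pinane. Hydrogen-atom transfer to an exocyclic methylene on a verbenone-derived bicyclo[3.1.1]heptane triggers scission of the cyclobutane, which releases ring B as a cyclohexene and C4 as a tertiary radical; this radical adds to a tethered C3 aldehyde. One operation thus remodels the bicycle into the trans-decalin, closes ring A and sets the C3 carbinol. The precursor is a 2-methylenepinane bearing the complete Z-enoate side chain and a 3-oxopropyl group.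

Key step: step 9

Remark: labdane numbers (C1 to C20) are used in all explanations; in the pinane intermediates, pinane C1, C2, C3, C4, C5, C6 and C7 are labdane C7, C8, C9, C10, C5, C4 and C6. Compounds 1, 2 and 11 are taken as commercial. The target is in the ent-labdane series, (3R,5S,7R,9S,10R).

Step 1
Reactants: 1 (1S,5S)-verbenone; 2 2-(2-bromoethyl)-1,3-dioxolane
Product: 5 (1S,5R)-3-allyl-4-[2-(1,3-dioxolan-2-yl)ethyl]-4,6,6-trimethylbicyclo[3.1.1]heptan-2-one (both new groups anti to the CMe2 bridge), via Grignard reagent 3 (not isolated), via magnesium enolate 4 (not isolated)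
Conditions: 2, Mg, THF, 25 °C; then CuBr·SMe2 (20 mol %), 1, THF, −40 → −10 °C; then allyl bromide, HMPA, −10 °C → rt
Reagents that add atoms: allyl bromide, C=CCBr
Why: Copper-catalysed conjugate addition of the Grignard reagent takes place on the enone face opposite the CMe2 bridge and so sets the quaternary C10 with the new chain anti to the bridge, and the magnesium enolate is then C-allylated at C9 on the same open face (tandem 1,4-addition and enolate alkylation).

Step 2
Reactants: 5 the 3-allyl ketone with allyl anti to the bridge
Product: 7 the C3 epimer of 5 (allyl syn to the CMe2 bridge and cis to the C4 methyl), via lithium enolate 6 (not isolated)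
Conditions: LiN(iPr)2, THF, −78 → 0 °C; then AcOH, THF, −78 °C
Reagents that add atoms: none
Why: C9 carries the only enolisable hydrogen (the bridgehead cannot enolise), and kinetic protonation of the planar lithium enolate on the face opposite the CMe2 bridge should deliver hydrogen anti and leave the allyl group syn to the bridge and cis to the C10 methyl, which is the C9 configuration of the target (kinetic enolate protonation).

Step 3
Reactants: 7 the 3-allyl ketone with allyl syn to the bridge
Product: 9 the 3-(2-hydroxyethyl) ketone, via aldehyde 8 (not isolated)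
Conditions: O3, CH2Cl2/MeOH, −78 °C; Me2S; then NaBH4, −78 → −30 °C
Reagents that add atoms: ozone, O=[O+][O-]
Why: Ozonolysis cleaves the only alkene, and NaBH4 at low temperature reduces the unhindered aldehyde much faster than the bicyclic ketone flanked by a bridgehead and a branched carbon (ozonolysis with chemoselective borohydride reduction).

Step 4
Reactants: 9 the 3-(2-hydroxyethyl) ketone
Product: 10 the 3-(2-iodoethyl) ketone
Conditions: I2, PPh3, imidazole, CH2Cl2, 0 °C
Reagents that add atoms: iodine, II
Why: Appel-type iodination converts the primary alcohol into the iodide under buffered conditions that leave the acetal and the epimerisable ketone untouched.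

Step 5
Reactants: 11 methyl but-2-ynoate
Product: 12 methyl (Z)-3-iodobut-2-enoate
Conditions: NaI, AcOH, 110 °C
Reagents that add atoms: sodium iodide, [Na+].[I-]
Why: Anti hydroiodination of the ynoate places iodine at C13 cis to the ester and so fixes the Z geometry of the later C13=C14 bond.

Step 6
Reactants: 10 the 3-(2-iodoethyl) ketone; 12 methyl (Z)-3-iodobut-2-enoate
Product: 14 methyl (2Z)-5-{(1S,5R)-4-[2-(1,3-dioxolan-2-yl)ethyl]-4,6,6-trimethyl-2-oxobicyclo[3.1.1]heptan-3-yl}-3-methylpent-2-enoate, via alkylzinc iodide 13 (not isolated)
Conditions: Zn dust, LiCl, THF, 40 °C; then 12, Pd(PPh3)4 (5 mol %), THF, rt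
Reagents that add atoms: none
Why: Zinc insertion into the primary iodide gives a ketone-tolerant alkylzinc iodide that couples with the vinyl iodide under palladium catalysis with retention of the Z geometry (Negishi coupling), forming the C12–C13 bond under neutral conditions that do not epimerise C9.

Step 7
Reactants: 14 the keto ester acetal
Product: 15 the 2-methylene analogue of 14
Conditions: Zn, CH2Br2, TiCl4, THF/CH2Cl2, 0 °C → rt
Reagents that add atoms: dibromomethane, BrCBr
Why: The Takai–Lombardo reagent methylenates the hindered ketone chemoselectively in the presence of the ester and is not basic, so the contra-thermodynamic C9 centre is kept and from here on is no longer epimerisable.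

Step 8
Reactants: 15 the methylene acetal
Product: 16 methyl (2Z)-3-methyl-5-[(1S,5R)-4,6,6-trimethyl-2-methylene-4-(3-oxopropyl)bicyclo[3.1.1]heptan-3-yl]pent-2-enoate
Conditions: PPTS, acetone/H2O, 50 °C
Reagents that add atoms: water, O
Why: Mild acid-catalysed transacetalisation to acetone frees the aldehyde, and PPTS is too weak an acid to protonate the strained methylenecyclobutane or isomerise the enoate.

Step 9
Reactants: 16 the methylene pinane aldehyde
Product: 17 methyl ent-3β-hydroxylabda-7,13Z-dien-15-oate (trans-decalin, equatorial 3-OH)
Conditions: Fe(acac)3 (30 mol %), PhSiH3, degassed EtOH, 60 °C, high dilution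
Reagents that add atoms: none
Why: Proposed new method: the iron hydride generated from Fe(acac)3 and PhSiH3 should transfer a hydrogen atom to the terminal carbon C17 of the exocyclic alkene, the tertiary cyclobutylcarbinyl radical at C8 should open by β-scission of the strained C7–C4 bond (the pinene radical-clock process) to give the 7,8-alkene and a tertiary radical at C4, and this radical should add to the C3 aldehyde, the alkoxy radical being reduced and protonated in ethanol. The closest known reaction types are the Fe(acac)3/PhSiH3 reductive radical cyclisation of alkene-tethered ketones and aldehydes and the hydrogen-atom-transfer ring opening of β-pinene; only their combination in one cascade is new. Ring A closes by 6-exo-trig attack of C4 on the carbonyl carbon, while ring B is not closed but set free from the bicycle. The new stereocentre C3 is controlled by a chair transition state with the carbonyl oxygen pseudo-equatorial, away from the axial hydrogens on C1 and C5, and the reversibility of radical addition to a carbonyl group works in the same direction; C5, C9 and C10 are carried over, and the trans ring fusion follows from the trans arrangement of the C5–C4 bond and the C10 chain fixed in step 1. The step needs hydrogen-atom transfer only at the 1,1-disubstituted alkene, which the electron-poor trisubstituted enoate and the slower-reacting trisubstituted product alkene allow with a limited amount of silane, and it needs ring scission to outrun attack of the C8 radical on the aldehyde, which the strain release and the reversibility of that attack should secure.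

Step 10
Reactants: 17 the 7,8-alkene
Product: 18 the 7,8-epoxide of 17 (oxygen on the face opposite the C10 methyl)
Conditions: mCPBA, NaHCO3, CH2Cl2, 0 °C
Reagents that add atoms: mCPBA, O=C(OO)c1cccc(Cl)c1
Why: Peracid epoxidation is selective for the electron-rich trisubstituted 7,8-alkene over the enoate and should occur on the face opposite the axial C10 methyl, although either epoxide face would serve because C7 is set again in step 13 (Prilezhaev epoxidation).

Step 11
Reactants: 18 the 7,8-epoxide
Product: 19 methyl ent-3β,7α-dihydroxylabda-8(17),13Z-dien-15-oate (C7 epimer of the target, axial 7-OH)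
Conditions: Cp2TiCl2, Mn dust, THF, rt; aqueous HCl work-up
Reagents that add atoms: none
Why: Cp2TiCl (trivalent titanium, formed in the flask) opens the epoxide homolytically at the tertiary C8, a second Cp2TiCl traps the radical and β-hydride elimination toward the unhindered C17 methyl gives the exocyclic 8(17)-alkene with the C7–O bond intact, under neutral conditions that spare the enoate (titanocene-mediated isomerisation of an epoxide to an allylic alcohol).

Step 12
Reactants: 19 the axial allylic alcohol
Product: 20 methyl ent-3β-hydroxy-7-oxolabda-8(17),13Z-dien-15-oate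
Conditions: MnO2, CH2Cl2, rt
Reagents that add atoms: none
Why: MnO2 oxidises only the allylic C7 alcohol and leaves the saturated C3 alcohol untouched (chemoselective allylic oxidation).

Step 13
Reactants: 20 the α-methylene ketone
Product: 21 the target, methyl (3R,5S,7R,9S,10R,13Z)-3,7-dihydroxylabda-8(17),13-dien-15-oate
Conditions: NaBH4, CeCl3·7H2O, MeOH, −78 °C
Reagents that add atoms: none
Why: Luche reduction adds hydride 1,2 to the enone along the axial trajectory on the face opposite the axial C10 methyl, which sets C7 with the equatorial hydroxyl cis to that methyl and leaves the ester and both alkenes alone.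

Compound list

1 | (1S,5S)-(−)-verbenone, (1S,5S)-4,6,6-trimethylbicyclo[3.1.1]hept-3-en-2-one | O=C1[C@H]2C[C@H](C2(C)C)C(C)=C1 | starting material
2 | 2-(2-bromoethyl)-1,3-dioxolane | BrCCC1OCCO1 | starting material
3 | [2-(1,3-dioxolan-2-yl)ethyl]magnesium bromide | Br[Mg]CCC1OCCO1 | intermediate (not isolated)
4 | bromomagnesium enolate of the 1,4-adduct, new chain anti to the CMe2 bridge | Br[Mg]OC=1[C@H]2C[C@H](C2(C)C)[C@@](C)(CCC3OCCO3)C=1 | intermediate (not isolated)
5 | (1S,5R)-3-allyl-4-[2-(1,3-dioxolan-2-yl)ethyl]-4,6,6-trimethylbicyclo[3.1.1]heptan-2-one; allyl and dioxolanylethyl anti to the CMe2 bridge, C4 methyl syn to it | O=C1[C@H]2C[C@H](C2(C)C)[C@@](C)(CCC3OCCO3)[C@H]1CC=C | intermediate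
6 | lithium enolate of 5 | [Li]OC=1[C@H]2C[C@H](C2(C)C)[C@@](C)(CCC3OCCO3)C=1CC=C | intermediate (not isolated)
7 | C3 epimer of 5; allyl syn to the CMe2 bridge and cis to the C4 methyl | O=C1[C@H]2C[C@H](C2(C)C)[C@@](C)(CCC3OCCO3)[C@@H]1CC=C | intermediate
8 | 3-(2-oxoethyl) analogue of 7 | O=C1[C@H]2C[C@H](C2(C)C)[C@@](C)(CCC3OCCO3)[C@@H]1CC=O | intermediate (not isolated)
9 | 3-(2-hydroxyethyl) analogue of 7 | O=C1[C@H]2C[C@H](C2(C)C)[C@@](C)(CCC3OCCO3)[C@@H]1CCO | intermediate
10 | 3-(2-iodoethyl) analogue of 7 | O=C1[C@H]2C[C@H](C2(C)C)[C@@](C)(CCC3OCCO3)[C@@H]1CCI | intermediate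
11 | methyl but-2-ynoate | CC#CC(=O)OC | starting material
12 | methyl (Z)-3-iodobut-2-enoate | I/C(C)=C\C(=O)OC | intermediate
13 | alkylzinc iodide from 10 | O=C1[C@H]2C[C@H](C2(C)C)[C@@](C)(CCC3OCCO3)[C@@H]1CC[Zn]I | intermediate (not isolated)
14 | methyl (2Z)-5-{(1S,5R)-4-[2-(1,3-dioxolan-2-yl)ethyl]-4,6,6-trimethyl-2-oxobicyclo[3.1.1]heptan-3-yl}-3-methylpent-2-enoate, ring stereochemistry as in 7 | O=C1[C@H]2C[C@H](C2(C)C)[C@@](C)(CCC3OCCO3)[C@@H]1CC/C(C)=C\C(=O)OC | intermediate
15 | 2-methylene analogue of 14 | C=C1[C@H]2C[C@H](C2(C)C)[C@@](C)(CCC3OCCO3)[C@@H]1CC/C(C)=C\C(=O)OC | intermediate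
16 | methyl (2Z)-3-methyl-5-[(1S,5R)-4,6,6-trimethyl-2-methylene-4-(3-oxopropyl)bicyclo[3.1.1]heptan-3-yl]pent-2-enoate | C=C1[C@H]2C[C@H](C2(C)C)[C@@](C)(CCC=O)[C@@H]1CC/C(C)=C\C(=O)OC | intermediate
17 | methyl ent-3β-hydroxylabda-7,13Z-dien-15-oate; trans-decalin, 3-OH equatorial, H-5 and H-9 on the face opposite the C10 methyl | CC1=CC[C@@H]2C(C)(C)[C@H](O)CC[C@@]2(C)[C@@H]1CC/C(C)=C\C(=O)OC | intermediate
18 | 7,8-epoxide of 17, oxygen on the face opposite the C10 methyl | C[C@]12O[C@H]1C[C@@H]1C(C)(C)[C@H](O)CC[C@@]1(C)[C@@H]2CC/C(C)=C\C(=O)OC | intermediate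
19 | methyl ent-3β,7α-dihydroxylabda-8(17),13Z-dien-15-oate (axial 7-OH) | C=C1[C@@H](O)C[C@@H]2C(C)(C)[C@H](O)CC[C@@]2(C)[C@@H]1CC/C(C)=C\C(=O)OC | intermediate
20 | methyl ent-3β-hydroxy-7-oxolabda-8(17),13Z-dien-15-oate | C=C1C(=O)C[C@@H]2C(C)(C)[C@H](O)CC[C@@]2(C)[C@@H]1CC/C(C)=C\C(=O)OC | intermediate
21 | methyl (3R,5S,7R,9S,10R,13Z)-3,7-dihydroxylabda-8(17),13-dien-15-oate (ent-3β,7β; both hydroxyls equatorial) | C=C1[C@H](O)C[C@@H]2C(C)(C)[C@H](O)CC[C@@]2(C)[C@@H]1CC/C(C)=C\C(=O)OC | target

Total step count: 13. Longest linear sequence: 12 steps (1 to 21 through steps 1 to 4 and 6 to 13).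

Steps most likely to fail

1. Step 9 (proposed new method). The first-formed C8 radical may attack the aldehyde before the cyclobutane opens, the C4 radical may be reduced before it cyclises, or the new 7,8-alkene may be over-reduced. The fallback sets out from 15 and comes back at 17, and separates ring opening from ring closure with known chemistry. With the acetal still in place, CoCl(salen) (a trivalent cobalt complex; salen = N,N′-bis(3,5-di-tert-butylsalicylidene)cyclohexane-1,2-diamine dianion) and catalytic PhSiH3 in benzene should isomerise the methylenecyclobutane by hydrogen-atom transfer, ring scission and hydrogen-atom return to the diene acetal F1, which carries the 7,8-alkene and an isopropenyl group on C5. PPTS in wet acetone then frees the diene aldehyde F2. The known Fe(acac)3/PhSiH3 reductive cyclisation of an alkene-tethered aldehyde, selective for the 1,1-disubstituted isopropenyl group, should close ring A to 17.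

2. Step 2. The enolate may be protonated on oxygen and tautomerise without facial control, or the product may revert to the more stable anti epimer on work-up. The fallback sets out from 5 and comes back at 7, and replaces protonation by irreversible hydrogen-atom delivery. The lithium enolate of 5 is brominated with N-bromosuccinimide to the α-bromo ketone F3. Bu3SnH with AIBN in benzene at 80 °C then generates the planar α-keto radical at C9, which should take hydrogen from the tin hydride on the face opposite the CMe2 bridge to give 7.

3. Step 1. C-allylation of the hindered magnesium enolate may be slow and lose to proton transfer or O-allylation. The fallback sets out from 1 (with Grignard reagent 3) and comes back at 5. After the same copper-catalysed 1,4-addition the enolate is trapped on oxygen with allyl chloroformate to give the allyl enol carbonate F4. Pd(PPh3)4 in THF then effects decarboxylative allylation (Tsuji allylation), which should deliver the allyl group to C9 on the open face and give 5.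

Further compounds

F1 | step 9 | methyl (2Z)-5-[2-[2-(1,3-dioxolan-2-yl)ethyl]-2,6-dimethyl-3-(prop-1-en-2-yl)cyclohex-5-en-1-yl]-3-methylpent-2-enoate; side chain, C10 methyl and isopropenyl all cis (labdane C9, C10, C5 as in 17) | CC1=CC[C@H](C(C)=C)[C@@](C)(CCC2OCCO2)[C@@H]1CC/C(C)=C\C(=O)OC
F2 | step 9 | methyl (2Z)-5-[2,6-dimethyl-2-(3-oxopropyl)-3-(prop-1-en-2-yl)cyclohex-5-en-1-yl]-3-methylpent-2-enoate, stereochemistry as in F1 | CC1=CC[C@H](C(C)=C)[C@@](C)(CCC=O)[C@@H]1CC/C(C)=C\C(=O)OC
F3 | step 2 | (1S,5R)-3-allyl-3-bromo-4-[2-(1,3-dioxolan-2-yl)ethyl]-4,6,6-trimethylbicyclo[3.1.1]heptan-2-one, bromine anti and allyl syn to the CMe2 bridge | O=C1[C@H]2C[C@H](C2(C)C)[C@@](C)(CCC3OCCO3)[C@]1(Br)CC=C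
F4 | step 1 | allyl (1S,5R)-4-[2-(1,3-dioxolan-2-yl)ethyl]-4,6,6-trimethylbicyclo[3.1.1]hept-2-en-2-yl carbonate | C=CCOC(=O)OC=1[C@H]2C[C@H](C2(C)C)[C@@](C)(CCC3OCCO3)C=1
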